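**Plan**

1. Target: (4S,5R,8R,9S,10R)-labd-13-en-16,15-olide-17,19-dioic acid. Labdane numbering is used throughout: decalin C-1 to C-10, side chain C-11/C-12, butenolide C-13 to C-16, C-17 = CO2H on C-8, C-18 = CH3 and C-19 = CO2H on C-4, C-20 = CH3 on C-10.
2. Retrosynthesis: cut C-12–C-13 (butenolide joined last by sp3–sp2 coupling); then cut C-3–C-4 and C-5–C-10 together in a retro-[4+2] that opens rings A and B; then C-4=C-5 (Z-olefination), C-7–C-8 (enolate alkylation) and C-9–C-10 (conjugate addition).
3. Enabling feature: ring A is a cyclohexane whose C-3–C-4 and C-5–C-10 bonds are the two σ-bonds that a C-10=C-1–C-2=C-3 diene and a C-4=C-5 2-methyl-enoate form. Ring B (C-5 to C-10) is the ring through the four-carbon tether C-6 to C-9, so one intramolecular cycloaddition builds the decalin and C-4, C-5 and C-10 (two quaternary).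
4. Helpers: C-17 and C-12 are held as a δ-lactone across C-8/C-9. It fixes C-8 trans to C-9, locks the tether in a chair for the cycloaddition, and is opened later by iodide to the C-17 silyl ester and C-12 iodide. The C-1=C-2 alkene left by the cycloaddition is hydrogenated.
5. Forward: dienylboronate → Rh-catalysed asymmetric 1,4-addition to 5,6-dihydro-2H-pyran-2-one → trans alkylation → aldehyde → (Z)-enoate → cycloaddition (rings A and B) → H2 → Me3SiI (lactone opening and ester cleavage to the bis-silyl ester iodide, carried on without hydrolysis) → Negishi coupling with 3-bromofuran-2(5H)-one and desilylation on work-up.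
6. Stereochemistry: C-9 by catalyst control ((S)-BINAP/Rh); C-8 by alkylation anti to C-9 (also the thermodynamic position); C-4, C-5 and C-10 by the cycloaddition (lactone-locked chair tether, E-diene, Z-enoate).

Key step: step 6

**Route**

Step 1
Reactants: 1 acrolein; 2 2,2'-(ethane-1,1-diyl)bis(4,4,5,5-tetramethyl-1,3,2-dioxaborolane)
Product: 4 4,4,5,5-tetramethyl-2-[(2Z)-penta-2,4-dien-2-yl]-1,3,2-dioxaborolane, via lithiated diboronate 3 (not isolated)
Conditions: 2, lithium 2,2,6,6-tetramethylpiperidide, THF, 0 °C; then 1, −78 → 23 °C; H2O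
Reagents that add atoms: none
Why: Boron-Wittig olefination, in which the α,α-diboryl carbanion adds 1,2 to the aldehyde and the adduct loses lithium pinacolborate by syn B–O elimination, the remaining boryl group eclipsing hydrogen and so ending trans to the vinyl group (methyl cis to vinyl).

Step 2
Reactants: 4 4,4,5,5-tetramethyl-2-[(2Z)-penta-2,4-dien-2-yl]-1,3,2-dioxaborolane; 5 5,6-dihydro-2H-pyran-2-one
Product: 6 (4S)-4-[(2E)-penta-2,4-dien-2-yl]oxan-2-one
Conditions: [Rh(cod)OH]2 (2.5 mol %), (S)-BINAP (6 mol %), 1,4-dioxane/H2O (10:1), 60 °C; then 1 M HCl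
Reagents that add atoms: none
Why: Rhodium-catalysed asymmetric 1,4-addition of an alkenylboron reagent to an α,β-unsaturated δ-lactone (Hayashi–Miyaura reaction), in which the (S)-BINAP–Rh alkenyl species should insert the enoate on the face that gives the (4S) centre (C-9) with retention of the diene geometry, the acid work-up re-closing any opened lactone.

Step 3
Reactants: 6 (4S)-4-[(2E)-penta-2,4-dien-2-yl]oxan-2-one; 7 3-bromo-1,1-dimethoxypropane
Product: 9 (3R,4S)-3-(3,3-dimethoxypropyl)-4-[(2E)-penta-2,4-dien-2-yl]oxan-2-one, via lithium enolate 8 (not isolated)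
Conditions: LiN(iPr)2, THF, −78 °C; then 7, HMPA, −78 → −30 °C
Reagents that add atoms: none
Why: Alkylation of a δ-lactone lithium enolate with a primary bromide, the electrophile entering anti to the dienyl group on the neighbouring carbon to set C-8 trans to C-9, which is also the thermodynamically preferred diequatorial arrangement.

Step 4
Reactants: 9 (3R,4S)-3-(3,3-dimethoxypropyl)-4-[(2E)-penta-2,4-dien-2-yl]oxan-2-one
Product: 10 3-[(3R,4S)-2-oxo-4-[(2E)-penta-2,4-dien-2-yl]oxan-3-yl]propanal
Conditions: AcOH/THF/H2O (3:1:1), 40 °C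
Reagents that add atoms: water (O)
Why: Mild acid hydrolysis of a dimethyl acetal, which should leave the lactone, both stereocentres and the diene untouched.

Step 5
Reactants: 10 3-[(3R,4S)-2-oxo-4-[(2E)-penta-2,4-dien-2-yl]oxan-3-yl]propanal; 11 ethyl 2-[bis(2,2,2-trifluoroethoxy)phosphoryl]propanoate
Product: 13 ethyl (2Z)-2-methyl-5-[(3R,4S)-2-oxo-4-[(2E)-penta-2,4-dien-2-yl]oxan-3-yl]pent-2-enoate, via potassium phosphonate 12 (not isolated)
Conditions: 11, KN(SiMe3)2, 18-crown-6, THF, −78 °C; then 10, −78 °C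
Reagents that add atoms: none
Why: Still–Gennari olefination, in which the electron-poor phosphonate anion with a dissociated potassium counter-ion adds irreversibly and eliminates fast, giving the (Z)-2-methyl enoate with C-6 and the ester cis.

Step 6
Reactants: 13 ethyl (2Z)-2-methyl-5-[(3R,4S)-2-oxo-4-[(2E)-penta-2,4-dien-2-yl]oxan-3-yl]pent-2-enoate
Product: 14 ethyl (4S,5R,8R,9S,10R)-13,14,15,16-tetranorlabd-1-en-17,12-olid-19-oate
Conditions: PhMe (0.01 M), BHT (cat.), sealed tube, 170–185 °C
Reagents that add atoms: none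
Why: Concerted, suprafacial thermal [4+2] cycloaddition of the C-10=C-1–C-2=C-3 diene onto the C-4=C-5 (Z)-enoate, the closest known reaction type being the type 1 intramolecular Diels–Alder reaction of 1,7,9-decatrienoates to trans-fused, angularly methylated octalins. Ring A is closed as the cyclohexene of the cycloadduct (both new σ-bonds, C-3–C-4 and C-5–C-10, lie in it), and ring B is closed at the same time by the C-5–C-10 bond through the four-carbon tether C-6 to C-9 in a chair. C-10 and C-5 are controlled by the tether: the trans-fused δ-lactone holds the C-8 and C-9 substituents equatorial, so only one diene face can reach the enoate through a chair, and the E-diene with the tether exo gives the trans ring fusion (10β-CH3, 5α-H). C-4 is controlled by the Z-geometry of the enoate, which in this transition state places the ester exo and cis to C-6, hence 4β-CO2Et and 4α-CH3. The step needs trans- over cis-fusion and cycloaddition over the 1,5-hydrogen shift of the Z-methyl diene; the first should be secured by the methyl-endo/ester-exo preference typical of 2-methylacrylate dienophiles together with the all-chair arrangement of lactone and tether, the second by high dilution and the lowest workable temperature.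

Step 7
Reactants: 14 ethyl (4S,5R,8R,9S,10R)-13,14,15,16-tetranorlabd-1-en-17,12-olid-19-oate
Product: 15 ethyl (4S,5R,8R,9S,10R)-13,14,15,16-tetranorlabdan-17,12-olid-19-oate
Conditions: H2 (1–3 atm), 10% Pd/C, EtOAc, 23 °C
Reagents that add atoms: none
Why: Heterogeneous hydrogenation of the only C=C bond, a cis-disubstituted cyclohexene, which creates no stereocentre and leaves the ester and lactone untouched.

Step 8
Reactants: 15 ethyl (4S,5R,8R,9S,10R)-13,14,15,16-tetranorlabdan-17,12-olid-19-oate
Product: 16 bis(trimethylsilyl) (4S,5R,8R,9S,10R)-12-iodo-13,14,15,16-tetranorlabdane-17,19-dioate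
Conditions: Me3SiI (5 equiv), CHCl3, 60 °C; then evaporation of all volatiles at ≤ 25 °C and co-evaporation with PhMe under Ar (no aqueous work-up), crude residue used at once
Reagents that add atoms: iodotrimethylsilane (C[Si](C)(C)I)
Why: Ester cleavage by iodotrimethylsilane (O-silylation, then SN2 attack of iodide on the alkyl carbon), which should open the lactone at primary C-12 to the ω-iodo trimethylsilyl ester and dealkylate the hindered axial ethyl ester at its ethyl group, where the congestion around C-19 does not matter; leaving out any aqueous work-up keeps both carboxyl groups silylated, so that the C-17 carboxyl cannot close back onto C-12 and no acidic proton is carried into the organozinc step.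

Step 9
Reactants: 16 bis(trimethylsilyl) (4S,5R,8R,9S,10R)-12-iodo-13,14,15,16-tetranorlabdane-17,19-dioate; 17 3-bromofuran-2(5H)-one
Product: 20 (4S,5R,8R,9S,10R)-labd-13-en-16,15-olide-17,19-dioic acid (target), via alkylzinc iodide 18 (not isolated), via silylated coupling product 19 (not isolated)
Conditions: Zn dust, LiCl, THF, 40 °C; then 17, Pd(OAc)2 (5 mol %), SPhos (10 mol %), THF, 23–40 °C; aq. citric acid
Reagents that add atoms: none
Why: Negishi coupling, in which zinc inserts into the primary C–I bond of the silyl-masked diacid, the SPhos–palladium catalyst joins the alkylzinc to the α-bromo-butenolide as with other α-halo enones and enoates faster than β-hydride elimination, and the mildly acidic aqueous work-up hydrolyses both trimethylsilyl esters to the free acids.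

**Compound list**

1 | acrolein (prop-2-enal) | C=CC=O | starting material
2 | 2,2'-(ethane-1,1-diyl)bis(4,4,5,5-tetramethyl-1,3,2-dioxaborolane) | CC(B1OC(C)(C)C(C)(C)O1)B1OC(C)(C)C(C)(C)O1 | starting material
3 | lithium 1,1-bis(4,4,5,5-tetramethyl-1,3,2-dioxaborolan-2-yl)ethan-1-ide | [Li+].C[C-](B1OC(C)(C)C(C)(C)O1)B1OC(C)(C)C(C)(C)O1 | intermediate
4 | 4,4,5,5-tetramethyl-2-[(2Z)-penta-2,4-dien-2-yl]-1,3,2-dioxaborolane | C=C/C=C(\C)B1OC(C)(C)C(C)(C)O1 | intermediate
5 | 5,6-dihydro-2H-pyran-2-one | O=C1C=CCCO1 | starting material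
6 | (4S)-4-[(2E)-penta-2,4-dien-2-yl]oxan-2-one | O=C1C[C@@H](/C(C)=C/C=C)CCO1 | intermediate
7 | 3-bromo-1,1-dimethoxypropane | COC(CCBr)OC | starting material
8 | lithium (4S)-4-[(2E)-penta-2,4-dien-2-yl]-5,6-dihydro-4H-pyran-2-olate (lithium enolate of 6) | [Li+].[O-]C1=C[C@@H](/C(C)=C/C=C)CCO1 | intermediate
9 | (3R,4S)-3-(3,3-dimethoxypropyl)-4-[(2E)-penta-2,4-dien-2-yl]oxan-2-one | O=C1[C@H](CCC(OC)OC)[C@@H](/C(C)=C/C=C)CCO1 | intermediate
10 | 3-[(3R,4S)-2-oxo-4-[(2E)-penta-2,4-dien-2-yl]oxan-3-yl]propanal | O=C1[C@H](CCC=O)[C@@H](/C(C)=C/C=C)CCO1 | intermediate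
11 | ethyl 2-[bis(2,2,2-trifluoroethoxy)phosphoryl]propanoate | CCOC(=O)C(C)P(=O)(OCC(F)(F)F)OCC(F)(F)F | starting material
12 | potassium salt of 11 (phosphonate carbanion) | [K+].CCOC(=O)[C-](C)P(=O)(OCC(F)(F)F)OCC(F)(F)F | intermediate
13 | ethyl (2Z)-2-methyl-5-[(3R,4S)-2-oxo-4-[(2E)-penta-2,4-dien-2-yl]oxan-3-yl]pent-2-enoate | O=C1[C@H](CC/C=C(/C)C(=O)OCC)[C@@H](/C(C)=C/C=C)CCO1 | intermediate
14 | ethyl (4S,5R,8R,9S,10R)-13,14,15,16-tetranorlabd-1-en-17,12-olid-19-oate (trans-fused Δ1-octalin; δ-lactone from the C-17 carbonyl on C-8 to the oxygen on C-12; 4β-CO2Et, 4α-CH3, 10β-CH3) | C[C@]12C=CC[C@](C)(C(=O)OCC)[C@@H]1CC[C@@H](C(=O)OCC3)[C@@H]23 | intermediate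
15 | ethyl (4S,5R,8R,9S,10R)-13,14,15,16-tetranorlabdan-17,12-olid-19-oate | C[C@]12CCC[C@](C)(C(=O)OCC)[C@@H]1CC[C@@H](C(=O)OCC3)[C@@H]23 | intermediate
16 | bis(trimethylsilyl) (4S,5R,8R,9S,10R)-12-iodo-13,14,15,16-tetranorlabdane-17,19-dioate | C[C@]12CCC[C@](C)(C(=O)O[Si](C)(C)C)[C@@H]1CC[C@@H](C(=O)O[Si](C)(C)C)[C@@H]2CCI | intermediate
17 | 3-bromofuran-2(5H)-one | O=C1OCC=C1Br | starting material
18 | alkylzinc iodide of 16 (C-12–ZnI) | C[C@]12CCC[C@](C)(C(=O)O[Si](C)(C)C)[C@@H]1CC[C@@H](C(=O)O[Si](C)(C)C)[C@@H]2CC[Zn]I | intermediate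
19 | bis(trimethylsilyl) (4S,5R,8R,9S,10R)-labd-13-en-16,15-olide-17,19-dioate | C[C@]12CCC[C@](C)(C(=O)O[Si](C)(C)C)[C@@H]1CC[C@@H](C(=O)O[Si](C)(C)C)[C@@H]2CCC1=CCOC1=O | intermediate
20 | (4S,5R,8R,9S,10R)-labd-13-en-16,15-olide-17,19-dioic acid | C[C@]12CCC[C@](C)(C(=O)O)[C@@H]1CC[C@@H](C(=O)O)[C@@H]2CCC1=CCOC1=O | target

**Step count and risks**

Total steps: 9. Longest linear sequence: 9 steps (from 1 and 2 to 20).

Steps most likely to fail:

Step 6. The cycloaddition may run through the cis-fused (ester-endo) transition state, or the Z-methyl diene may undergo a 1,5-hydrogen shift before it cyclises at the temperature the trisubstituted enoate needs. Fallback, setting out from 10 and returning at 14: Horner–Wadsworth–Emmons reaction of 10 with ethyl 2-bromo-2-(diethoxyphosphoryl)acetate (NaH, THF) should give ethyl 2-bromo-5-[(3R,4S)-2-oxo-4-[(2E)-penta-2,4-dien-2-yl]oxan-3-yl]pent-2-enoate F1, either alkene geometry serving. This more reactive α-halo dienophile should cyclise at 80–110 °C to the 4-bromo-18-nor analogue of 14, ethyl (5R,8R,9S,10R)-4-bromo-13,14,15,16,18-pentanorlabd-1-en-17,12-olid-19-oate F2, as a mixture at C-4. Me2CuLi should then turn the tertiary α-bromo ester into its enolate by halogen–metal exchange, and iodomethane should alkylate it on the α-face, anti to the angular methyl, so that C-4 no longer depends on alkene geometry or on the endo/exo course; the product is 14.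

Step 2. Transmetallation of the α-branched dienylboronate may be slow, protodeboronation may compete, or the enantioselectivity may erode with the poorly electrophilic lactone. Fallback, setting out from 4 and returning at 6: Suzuki–Miyaura coupling of 4 with (E)-3-iodoprop-2-en-1-ol (Pd(PPh3)4, aq. K3PO4, THF) should give (2E,4E)-4-methylhepta-2,4,6-trien-1-ol F3. Johnson–Claisen rearrangement (triethyl orthoacetate, cat. EtCO2H, 130 °C) should give racemic ethyl (4E)-3-ethenyl-4-methylhepta-4,6-dienoate F4. Saponification and classical resolution through the salt with one enantiomer of 1-phenylethylamine should give (3R,4E)-3-ethenyl-4-methylhepta-4,6-dienoic acid F5. Chemoselective hydroboration of the isolated vinyl group with 9-BBN (one further equivalent for the acid), oxidation with NaBO3 and acidification should close the δ-lactone and return 6.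

Step 9. Zinc insertion may stall, the alkylzinc may be protonated if the silyl esters are partly hydrolysed by adventitious moisture, the C-17 silyl ester may close back onto C-12, or β-hydride elimination may occur at palladium. Fallback, setting out from 16 and returning at 20: brief stirring of 16 with ice-cold water should give (4S,5R,8R,9S,10R)-12-iodo-13,14,15,16-tetranorlabdane-17,19-dioic acid F6, which as the un-ionised acid should not lactonise quickly. tert-Butyl 2,2,2-trichloroacetimidate with catalytic BF3·OEt2 should convert both acids into di-tert-butyl (4S,5R,8R,9S,10R)-12-iodo-13,14,15,16-tetranorlabdane-17,19-dioate F7. The iodide should alkylate the lithium enolate (LiN(iPr)2, THF/HMPA, −78 °C) of 3-(phenylsulfanyl)oxolan-2-one to give di-tert-butyl (4S,5R,8R,9S,10R)-13-(phenylsulfanyl)labdan-16,15-olide-17,19-dioate F8. Oxidation with mCPBA at −78 °C should give di-tert-butyl (4S,5R,8R,9S,10R)-13-(phenylsulfinyl)labdan-16,15-olide-17,19-dioate F9. Its thermal syn-elimination (PhMe, 110 °C) towards the ring CH2 should give di-tert-butyl (4S,5R,8R,9S,10R)-labd-13-en-16,15-olide-17,19-dioate F10. CF3CO2H in CH2Cl2 then frees 20.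

**Further compounds**

F1 | step 6 | ethyl 2-bromo-5-[(3R,4S)-2-oxo-4-[(2E)-penta-2,4-dien-2-yl]oxan-3-yl]pent-2-enoate (either geometry) | O=C1[C@H](CCC=C(Br)C(=O)OCC)[C@@H](/C(C)=C/C=C)CCO1
F2 | step 6 | ethyl (5R,8R,9S,10R)-4-bromo-13,14,15,16,18-pentanorlabd-1-en-17,12-olid-19-oate (C-4 epimers) | C[C@]12C=CCC(Br)(C(=O)OCC)[C@@H]1CC[C@@H](C(=O)OCC3)[C@@H]23
F3 | step 2 | (2E,4E)-4-methylhepta-2,4,6-trien-1-ol | OC/C=C/C(C)=C/C=C
F4 | step 2 | ethyl (4E)-3-ethenyl-4-methylhepta-4,6-dienoate (racemic) | CCOC(=O)CC(/C(C)=C/C=C)C=C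
F5 | step 2 | (3R,4E)-3-ethenyl-4-methylhepta-4,6-dienoic acid | OC(=O)C[C@@H](/C(C)=C/C=C)C=C
F6 | step 9 | (4S,5R,8R,9S,10R)-12-iodo-13,14,15,16-tetranorlabdane-17,19-dioic acid | C[C@]12CCC[C@](C)(C(=O)O)[C@@H]1CC[C@@H](C(=O)O)[C@@H]2CCI
F7 | step 9 | di-tert-butyl (4S,5R,8R,9S,10R)-12-iodo-13,14,15,16-tetranorlabdane-17,19-dioate | C[C@]12CCC[C@](C)(C(=O)OC(C)(C)C)[C@@H]1CC[C@@H](C(=O)OC(C)(C)C)[C@@H]2CCI
F8 | step 9 | di-tert-butyl (4S,5R,8R,9S,10R)-13-(phenylsulfanyl)labdan-16,15-olide-17,19-dioate (C-13 epimers) | C[C@]12CCC[C@](C)(C(=O)OC(C)(C)C)[C@@H]1CC[C@@H](C(=O)OC(C)(C)C)[C@@H]2CCC1(Sc2ccccc2)CCOC1=O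
F9 | step 9 | di-tert-butyl (4S,5R,8R,9S,10R)-13-(phenylsulfinyl)labdan-16,15-olide-17,19-dioate | C[C@]12CCC[C@](C)(C(=O)OC(C)(C)C)[C@@H]1CC[C@@H](C(=O)OC(C)(C)C)[C@@H]2CCC1(S(=O)c2ccccc2)CCOC1=O
F10 | step 9 | di-tert-butyl (4S,5R,8R,9S,10R)-labd-13-en-16,15-olide-17,19-dioate | C[C@]12CCC[C@](C)(C(=O)OC(C)(C)C)[C@@H]1CC[C@@H](C(=O)OC(C)(C)C)[C@@H]2CCC1=CCOC1=O
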